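**Plan**

1. The target is a head-to-tail cyclodimer. Its 12-membered ring is built twice from three contiguous resorcinol carbons, a ketone carbon, and C-4 and C-3 of a 3-aryl-4-aroyl-5-aryl-1-methylcyclohexene. The two halves differ only at C-4 (3R,4S,5R versus 3R,4R,5R).
2. Retrosynthesis: (a) invert C-4 of the 3R,4R,5R half to reach the C2-symmetric endo,endo dimer, whose two C-4 centres are homotopic; (b) retro-[4+2] of one cyclohexene (cut C-3–C-4 and C-5–C-6) opens the 12-membered ring; (c) the same cut in the other cyclohexene gives two molecules of one monomer.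
3. Enabling feature: on each resorcinol ring the enone carbonyl and the (E)-3-methylbuta-1,3-dienyl group sit 1,3 to each other, so the monomer is both diene and dienophile and head-to-tail pairing closes the ring.
4. Forward order: Claisen–Schmidt condensation, Suzuki–Miyaura dienylation, then a cascade in which an intermolecular Diels–Alder reaction forms the first cyclohexene and an intramolecular one forms the second cyclohexene and the 12-membered ring together.
5. Stereochemistry: the E-enone gives trans C-4/C-5; endo approach to the boron-chelated enone gives cis C-3/C-4; the chiral borate sets the same absolute sense in both cycloadditions; base equilibration of the capped dimer then inverts one C-4, and acetal cleavage finishes the route.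

Key step: step 6

Remark: the two C(=O)–CH centres of the target have opposite relative configuration, so the target is treated as the singly C-4-inverted isomer of the C2-symmetric endo,endo cyclodimer.

Assumption: the (R)-ligand is taken to give the 3R,4S,5R series; if the sense of induction is opposite, the (S)-ligand is used.

Cyclohexene numbering used below: C-1 carries the methyl group (C-1=C-2), C-3 the resorcinol-type aryl, C-4 the aroyl group, C-5 the 2,4-dioxygenated phenyl.

**Step 1**
Reactants: 1 2-methylbut-1-en-3-yne
Product: 2 (E)-4,4,5,5-tetramethyl-2-(3-methylbuta-1,3-dien-1-yl)-1,3,2-dioxaborolane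
Conditions: pinacolborane, Cp2Zr(H)Cl (5 mol%), Et3N (10 mol%), neat, 60 °C
Reagents that add atoms: pinacolborane (CC1(C)OBOC1(C)C)
Why: Zirconium-hydride-catalysed hydroboration adds H–B syn across the terminal alkyne with boron at the terminal carbon, which fixes the E-alkenylboronate and leaves the 1,1-disubstituted alkene untouched.

**Step 2**
Reactants: 3 2,4-dihydroxybenzaldehyde
Product: 4 2,4-bis(methoxymethoxy)benzaldehyde
Conditions: MOMCl (2.5 equiv), K2CO3, acetone, 50 °C
Reagents that add atoms: chloromethyl methyl ether, MOMCl (COCCl)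
Why: Williamson-type O-alkylation of both phenoxides gives the bis-acetal, with heating needed for the hydrogen-bonded ortho-hydroxyl.

**Step 3**
Reactants: 5 1-(5-bromo-2,4-dihydroxyphenyl)ethanone
Product: 6 1-[5-bromo-2-hydroxy-4-(methoxymethoxy)phenyl]ethanone
Conditions: MOMCl (1.05 equiv), K2CO3, acetone, 0 °C to rt
Reagents that add atoms: chloromethyl methyl ether, MOMCl (COCCl)
Why: The 4-hydroxyl is the more acidic and accessible phenol while the 2-hydroxyl is held in a hydrogen bond to the acetyl group, so one equivalent of MOMCl should alkylate O-4 only and keep the 2-OH free as the later boron-binding site.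

**Step 4**
Reactants: 6 1-[5-bromo-2-hydroxy-4-(methoxymethoxy)phenyl]ethanone; 4 2,4-bis(methoxymethoxy)benzaldehyde
Product: 7 (E)-3-[2,4-bis(methoxymethoxy)phenyl]-1-[5-bromo-2-hydroxy-4-(methoxymethoxy)phenyl]prop-2-en-1-one
Conditions: KOH, EtOH/H2O, rt
Reagents that add atoms: none
Why: Claisen–Schmidt condensation (aldol addition, then E1cB dehydration) gives the thermodynamically favoured E-enone, and the acetal groups tolerate aqueous hydroxide.

**Step 5**
Reactants: 7 bromochalcone; 2 (E)-dienyl pinacol boronate
Product: 8 (E)-3-[2,4-bis(methoxymethoxy)phenyl]-1-[2-hydroxy-4-(methoxymethoxy)-5-[(E)-3-methylbuta-1,3-dien-1-yl]phenyl]prop-2-en-1-one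
Conditions: Pd(OAc)2 (5 mol%), SPhos (10 mol%), K3PO4, THF/H2O, 50 °C
Reagents that add atoms: none
Why: Suzuki–Miyaura coupling of the aryl bromide with the E-alkenylboronate proceeds with retention of alkene geometry; the electron-rich biarylphosphine offsets the deactivating para-phenoxide and the mild temperature avoids thermal self-cycloaddition of 8.

**Step 6**
Reactants: 8 diene-chalcone monomer (two molecules)
Product: 10 C2-symmetric endo,endo macrocyclic dimer as hexakis(methoxymethyl) ether (both cyclohexenes 3R,4S,5R; free phenol ortho to each ketone), via linear monoadduct 9 (not isolated)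
Conditions: (R)-VANOL [(R)-3,3'-diphenyl-2,2'-bi-1-naphthol], BH3·THF, AcOH, THF, rt (borate formation, 1.1 equiv per molecule of 8); then 8, PhCF3, 0.02 M, 4 Å MS, rt to 40 °C; MeOH/aq. NaHCO3 work-up
Reagents that add atoms: none
Why: Two borate-bound 2'-hydroxychalcone units react in turn as dienophiles in normal-demand [4+2] cycloadditions with the (E)-1-aryl-3-methylbutadiene units, the closest known reaction type being the chiral boron Lewis acid promoted Diels–Alder reaction of 2'-hydroxychalcones. The first, intermolecular cycloaddition closes one methylcyclohexene and gives 9; the second, intramolecular one closes the other methylcyclohexene and, through the same new bond between the enone alpha-carbon and the aryl-bearing diene terminus, the 12-membered ring. In each event the E-enone fixes the trans C-4/C-5 relationship, endo approach to the boron-chelated s-cis enone places the C-3 aryl cis to the aroyl group, and the (R)-ligand shields one enone face so that both cyclohexenes should receive the same 3R,4S,5R configuration. Head-to-tail regiochemistry (diene CH2 terminus to the enone beta-carbon) follows from the polarisation of the 1-aryl-3-methyl diene. Ring closure is expected to outrun oligomerisation because in 9 the remaining diene and the remaining boron-activated enone sit on cis-disposed neighbouring substituents of the first cyclohexene and are held face to face, which dilution supports.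

**Step 7**
Reactants: 10 C2-symmetric endo,endo dimer (hexakis ether, two free phenols)
Product: 11 C2-symmetric endo,endo dimer as octakis(methoxymethyl) ether
Conditions: MOMCl (4 equiv), K2CO3, acetone, 50 °C
Reagents that add atoms: chloromethyl methyl ether, MOMCl (COCCl)
Why: O-Alkylation of the two hydrogen-bonded phenols removes the acidic OH that would otherwise be deprotonated first in step 8 and leave each neighbouring ketone non-enolisable.

**Step 8**
Reactants: 11 C2-symmetric octakis(methoxymethyl) ether
Product: 12 octakis(methoxymethyl) ether of the target (one cyclohexene 3R,4S,5R; the other 3R,4R,5R)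
Conditions: NaOMe (0.5 equiv), MeOH/THF, 50 °C; AcOH quench; chromatographic separation, other isomers resubmitted
Reagents that add atoms: none
Why: Reversible enolisation (base-mediated epimerisation of a ketone alpha-stereocentre) equilibrates C-4 while C-3 and C-5 are untouched; in both C-4 epimers the aroyl group is cis to one flanking aryl and trans to the other, so the two arrangements should be close in energy, and because the two ketone-bearing carbons of 11 are homotopic the singly inverted 12 is the same compound whichever one inverts and should be the statistically favoured component.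

**Step 9**
Reactants: 12 octakis(methoxymethyl) ether of the target
Product: 13 target compound CNP0244682.3
Conditions: 3 M aq. HCl, MeOH/THF, 40 °C
Reagents that add atoms: none
Why: Acid-catalysed transacetalisation to methanol cleaves all eight aryl methoxymethyl ethers, and the ketone alpha-centres should not enolise appreciably under these mild acidic conditions, so the configuration from step 8 is kept.

**Compound list**

1 | 2-methylbut-1-en-3-yne | C=C(C)C#C | starting material
2 | (E)-4,4,5,5-tetramethyl-2-(3-methylbuta-1,3-dien-1-yl)-1,3,2-dioxaborolane | CC(=C)/C=C/B1OC(C)(C)C(C)(C)O1 | intermediate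
3 | 2,4-dihydroxybenzaldehyde | O=Cc1ccc(O)cc1O | starting material
4 | 2,4-bis(methoxymethoxy)benzaldehyde | COCOc1ccc(C=O)c(OCOC)c1 | intermediate
5 | 1-(5-bromo-2,4-dihydroxyphenyl)ethanone | CC(=O)c1cc(Br)c(O)cc1O | starting material
6 | 1-[5-bromo-2-hydroxy-4-(methoxymethoxy)phenyl]ethanone | CC(=O)c1cc(Br)c(OCOC)cc1O | intermediate
7 | (E)-3-[2,4-bis(methoxymethoxy)phenyl]-1-[5-bromo-2-hydroxy-4-(methoxymethoxy)phenyl]prop-2-en-1-one | COCOc1ccc(/C=C/C(=O)c2cc(Br)c(OCOC)cc2O)c(OCOC)c1 | intermediate
8 | (E)-3-[2,4-bis(methoxymethoxy)phenyl]-1-[2-hydroxy-4-(methoxymethoxy)-5-[(E)-3-methylbuta-1,3-dien-1-yl]phenyl]prop-2-en-1-one | COCOc1ccc(/C=C/C(=O)c2cc(/C=C/C(C)=C)c(OCOC)cc2O)c(OCOC)c1 | intermediate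
9 | linear monoadduct: (3R,4S,5R)-1-methylcyclohexene with 5-[(E)-3-(2,4-bis(methoxymethoxy)phenyl)prop-2-enoyl]-4-hydroxy-2-(methoxymethoxy)phenyl at C-3, 2-hydroxy-4-(methoxymethoxy)-5-[(E)-3-methylbuta-1,3-dienyl]benzoyl at C-4 (cis to the C-3 aryl) and 2,4-bis(methoxymethoxy)phenyl at C-5 (trans to the aroyl) | CC1=C[C@@H](c2cc(C(=O)/C=C/c3ccc(OCOC)cc3OCOC)c(O)cc2OCOC)[C@@H](C(=O)c2cc(/C=C/C(C)=C)c(OCOC)cc2O)[C@H](c2ccc(OCOC)cc2OCOC)C1 | intermediate (not isolated)
10 | C2-symmetric head-to-tail cyclodimer of 8: two (3R,4S,5R)-1-methylcyclohexenes; the C-3 aryl of each (4-hydroxy-2-(methoxymethoxy)phenyl, attached through C-1) carries at its C-5 the carbonyl of the C-4 aroyl group of the other cyclohexene (12-membered ring, OH ortho to each ketone); 2,4-bis(methoxymethoxy)phenyl at each C-5; C-3 aryl cis and C-5 aryl trans to the aroyl | CC1=C[C@H]2c3cc(c(O)cc3OCOC)C(=O)[C@@H]3[C@@H](C=C(C)C[C@H]3c3ccc(OCOC)cc3OCOC)c3cc(c(O)cc3OCOC)C(=O)[C@H]2[C@H](c2ccc(OCOC)cc2OCOC)C1 | intermediate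
11 | octakis(methoxymethyl) ether of the C2-symmetric endo,endo cyclodimer (10 with both ortho-ketone phenols capped) | CC1=C[C@H]2c3cc(c(OCOC)cc3OCOC)C(=O)[C@@H]3[C@@H](C=C(C)C[C@H]3c3ccc(OCOC)cc3OCOC)c3cc(c(OCOC)cc3OCOC)C(=O)[C@H]2[C@H](c2ccc(OCOC)cc2OCOC)C1 | intermediate
12 | octakis(methoxymethyl) ether of the target: as 11 but C-4 of one cyclohexene inverted (3R,4R,5R; aroyl trans to the C-3 aryl, cis to the C-5 aryl) | CC1=C[C@H]2c3cc(c(OCOC)cc3OCOC)C(=O)[C@H]3[C@@H](C=C(C)C[C@H]3c3ccc(OCOC)cc3OCOC)c3cc(c(OCOC)cc3OCOC)C(=O)[C@H]2[C@H](c2ccc(OCOC)cc2OCOC)C1 | intermediate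
13 | CNP0244682.3, the octaphenol (one cyclohexene 3R,4S,5R, the other 3R,4R,5R) | CC1=C[C@H]2c3cc(c(O)cc3O)C(=O)[C@H]3[C@@H](C=C(C)C[C@H]3c3ccc(O)cc3O)c3cc(c(O)cc3O)C(=O)[C@H]2[C@H](c2ccc(O)cc2O)C1 | target

**Step count**

Total steps: 9.
Longest linear sequence: 7 steps (5 → 6 → 7 → 8 → 10 → 11 → 12 → 13; steps 3 to 9).

**Steps most likely to fail**

1. Step 8. The equilibration may show no useful bias, may run on to inversion at both ketone-bearing carbons, or may give isomers that are hard to separate. The fallback sets out from 10. One of its two equivalent ortho-ketone phenols is capped with one equivalent of MOMCl (K2CO3, acetone) to give the mono-capped heptakis(methoxymethyl) ether F1. With NaOMe in MeOH only the ketone next to the capped phenol can enolise, because the other is shut down as its phenoxide, so inversion is confined to one carbon and gives the singly inverted heptakis(methoxymethyl) ether F2. Cleavage of F2 with HCl in MeOH rejoins the route at 13.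

2. Step 6. Oligomerisation may compete with ring closure, and endo or facial selectivity may erode in the intramolecular event. The fallback sets out from 8. The cascade is run without a chiral promoter on silica-supported silver nanoparticles (Ag/SiO2, CH2Cl2, 50 °C), a known catalyst type for cycloadditions of 2'-hydroxychalcones, at high dilution. This should give the racemic endo,endo dimer, that is 10 together with the enantiomeric macrocycle F3, which is removed by preparative chromatography on a chiral stationary phase. The route is rejoined at 10.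

3. Step 9. Protic acid may promote intramolecular ketalisation of a ketone with the flanking phenols, or addition of a phenol to the ring alkene, during acetal cleavage. The fallback sets out from 12. TMSOTf and 2,2'-bipyridyl in CH2Cl2 at 0 °C exchange the aryl methoxymethyl groups for trimethylsilyl groups under buffered, non-protic conditions and give the octakis(trimethylsilyl) ether F4. Methanolysis of F4 (MeOH, cat. citric acid, rt) rejoins the route at 13.

**Further compounds**

F1 | step 8 | heptakis(methoxymethyl) ether of the C2-symmetric endo,endo cyclodimer with one free ortho-ketone phenol | CC1=C[C@H]2c3cc(c(OCOC)cc3OCOC)C(=O)[C@@H]3[C@@H](C=C(C)C[C@H]3c3ccc(OCOC)cc3OCOC)c3cc(c(O)cc3OCOC)C(=O)[C@H]2[C@H](c2ccc(OCOC)cc2OCOC)C1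
F2 | step 8 | F1 inverted at C-4 of the cyclohexene whose ketone neighbours the capped phenol (that ring 3R,4R,5R) | CC1=C[C@H]2c3cc(c(OCOC)cc3OCOC)C(=O)[C@H]3[C@@H](C=C(C)C[C@H]3c3ccc(OCOC)cc3OCOC)c3cc(c(O)cc3OCOC)C(=O)[C@H]2[C@H](c2ccc(OCOC)cc2OCOC)C1
F3 | step 6 | enantiomer of 10 (both cyclohexenes 3S,4R,5S) | CC1=C[C@@H]2c3cc(c(O)cc3OCOC)C(=O)[C@H]3[C@H](C=C(C)C[C@@H]3c3ccc(OCOC)cc3OCOC)c3cc(c(O)cc3OCOC)C(=O)[C@@H]2[C@@H](c2ccc(OCOC)cc2OCOC)C1
F4 | step 9 | octakis(trimethylsilyl) ether of the target | CC1=C[C@H]2c3cc(c(O[Si](C)(C)C)cc3O[Si](C)(C)C)C(=O)[C@H]3[C@@H](C=C(C)C[C@H]3c3ccc(O[Si](C)(C)C)cc3O[Si](C)(C)C)c3cc(c(O[Si](C)(C)C)cc3O[Si](C)(C)C)C(=O)[C@H]2[C@H](c2ccc(O[Si](C)(C)C)cc2O[Si](C)(C)C)C1
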